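**Retrosynthetic overview**
1. Presumed biogenesis: the (6Z,9Z)-skipped diene gives a cis,cis-bis-epoxide. An acid enters at C10 with inversion, O9 closes onto C6 of the cis-6,7-epoxide with inversion, and O7 is released as the free alcohol.
2. The last disconnection is this closure, run with palmitate already on C10: oxolane C6–O9 bond ⇒ cis-6,7-epoxy-9-ol ⇒ (Z)-homoallylic alcohol. The C6/C7 oxirane forms first and the oxolane second, in one flask, as the final step.
3. C7–C8 ⇒ (Z)-hept-1-enyl cuprate (pentyllithium + acetylene) plus a terminal C8/C9 epoxide.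
4. C10–O(acyl) ⇒ Mitsunobu inversion of an erythro epoxy alcohol by palmitic acid itself. Esterification and stereo-correction are one operation, so no protecting group is needed and no diol has to be differentiated.
5. Epoxy alcohol ⇒ Sharpless kinetic resolution of the vinyl carbinol made from dec-9-enal and vinylmagnesium bromide.

Assumption: positions use oxylipin numbering (C1 = CH3 of the pentyl chain, C19 = terminal =CH2), the acyl group is hexadecanoyl, and dec-9-enal is bought as the flavour chemical.

**Step 1**
Reactants: 1 dec-9-enal; 2 vinylmagnesium bromide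
Product: 3 (±)-dodeca-1,11-dien-3-ol
Conditions: 2 (1.2 equiv), THF, −78 → 0 °C; aq. work-up
Reagents that add atoms: vinylmagnesium bromide (2), C=C[Mg]Br
Why: Grignard 1,2-addition to an unhindered aldehyde, in which the carbinol centre (C10) is made racemic on purpose and resolved in step 2.

**Step 2**
Reactants: 3 (±)-dodeca-1,11-dien-3-ol
Product: 4 (1S)-1-[(2R)-oxiran-2-yl]dec-9-en-1-ol (erythro; C9 R, C10 S)
Conditions: Ti(OiPr)4 (10 mol %), L-(+)-DIPT (13 mol %), t-BuOOH (0.45 equiv, decane), 4 Å MS, CH2Cl2, −20 °C
Reagents that add atoms: tert-butyl hydroperoxide, CC(C)(C)OO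
Why: In this Sharpless kinetic resolution (Katsuki–Sharpless epoxidation) with L-(+)-DIPT, the (S)-carbinol is epoxidised roughly two orders of magnitude faster than the (R)-carbinol and gives the erythro epoxy alcohol, so stopping below 50 % conversion should fix C9 (R) and C10 (S) in high ee, while the remote non-allylic C18=C19 alkene is inert to Ti/t-BuOOH.

**Step 3**
Reactants: 4 (1S)-1-[(2R)-oxiran-2-yl]dec-9-en-1-ol; 5 hexadecanoic (palmitic) acid
Product: 6 (1R)-1-[(2R)-oxiran-2-yl]dec-9-en-1-yl hexadecanoate (threo; C9 R, C10 R)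
Conditions: 5 (1.3 equiv), PPh3 (1.4 equiv), DIAD (1.4 equiv), toluene, 0 °C → rt
Reagents that add atoms: palmitic acid (5), CCCCCCCCCCCCCCCC(=O)O
Why: In this Mitsunobu esterification, SN2 attack of palmitate on the alkoxyphosphonium ion inverts C10 (S → R), so the acid reaches C10 with inversion as in an acid-initiated epoxide opening, the ester is placed before any second hydroxyl exists, and the oxirane survives the neutral medium.

**Step 4**
Reactants: 6 (1R)-1-[(2R)-oxiran-2-yl]dec-9-en-1-yl hexadecanoate; 7 pentyllithium; 8 acetylene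
Product: 11 (6Z,9R,10R)-9-hydroxynonadeca-6,18-dien-10-yl hexadecanoate, via lithium dipentylcuprate 9 (not isolated), via lithium di[(Z)-hept-1-enyl]cuprate 10 (not isolated)
Conditions: 7 (3.0 equiv), CuBr·SMe2 (1.5 equiv), Et2O, −40 °C; 8 (3.0 equiv), −50 → −25 °C; BF3·OEt2 (1.5 equiv), then 6, −78 °C; aq. NH4Cl/pH 7 buffer added at −78 °C
Reagents that add atoms: pentyllithium (7), [Li]CCCCC; acetylene (8), C#C
Why: Normant syn-carbocupration of acetylene gives the (Z)-alkenyl cuprate, whose BF3-assisted SN2 opening of the terminal epoxide at the unhindered CH2 (C8) keeps the Z geometry and leaves C9 untouched, while at −78 °C the boron-bound alkoxide is too weak a nucleophile for 1,2-acyl migration and cuprates do not add to esters.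

**Step 5**
Reactants: 11 (6Z,9R,10R)-9-hydroxynonadeca-6,18-dien-10-yl hexadecanoate
Product: 13 (6S,7S,9R,10R)-6,9-epoxy-7-hydroxynonadec-18-en-10-yl hexadecanoate, via cis-6,7-epoxy alcohol 12 (not isolated)
Conditions: VO(acac)2 (5 mol %), t-BuOOH (1.3 equiv, decane), CH2Cl2, 0 °C → rt; then CSA (10 mol %), rt
Reagents that add atoms: tert-butyl hydroperoxide, CC(C)(C)OO
Why: Hydroxyl-directed vanadium epoxidation of the (Z)-homoallylic alcohol through a chair transition state (C9 substituent equatorial, Z-alkene pseudo-equatorial) delivers oxygen syn to O9 and only to C6=C7, giving the (6R,7S)-cis-epoxide, which O9 then opens by a stereospecific 5-endo-tet SN2 attack at C6 (R → S; the only alternative is a strained 4-exo oxetane), so C7 (S) keeps its C–O bond and appears as the single free hydroxyl of the 2,5-trans-2,3-cis oxolane.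

**Compound list**
1 | dec-9-enal | C=CCCCCCCCC=O | starting material
2 | vinylmagnesium bromide | C=C[Mg]Br | starting material
3 | (±)-dodeca-1,11-dien-3-ol | C=CCCCCCCCC(O)C=C | intermediate
4 | (1S)-1-[(2R)-oxiran-2-yl]dec-9-en-1-ol | C=CCCCCCCC[C@H](O)[C@H]1CO1 | intermediate
5 | hexadecanoic (palmitic) acid | CCCCCCCCCCCCCCCC(=O)O | starting material
6 | (1R)-1-[(2R)-oxiran-2-yl]dec-9-en-1-yl hexadecanoate | C=CCCCCCCC[C@@H](OC(=O)CCCCCCCCCCCCCCC)[C@H]1CO1 | intermediate
7 | pentyllithium | [Li]CCCCC | starting material
8 | acetylene | C#C | starting material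
9 | lithium dipentylcuprate (not isolated) | [Li+].CCCCC[Cu-]CCCCC | intermediate
10 | lithium di[(Z)-hept-1-enyl]cuprate (not isolated) | [Li+].CCCCC/C=C\[Cu-]/C=C\CCCCC | intermediate
11 | (6Z,9R,10R)-9-hydroxynonadeca-6,18-dien-10-yl hexadecanoate | C=CCCCCCCC[C@@H](OC(=O)CCCCCCCCCCCCCCC)[C@H](O)C/C=C\CCCCC | intermediate
12 | (6R,7S,9R,10R)-6,7-epoxy-9-hydroxynonadec-18-en-10-yl hexadecanoate (cis-epoxide, not isolated) | C=CCCCCCCC[C@@H](OC(=O)CCCCCCCCCCCCCCC)[C@H](O)C[C@@H]1O[C@@H]1CCCCC | intermediate
13 | (6S,7S,9R,10R)-6,9-epoxy-7-hydroxynonadec-18-en-10-yl hexadecanoate = (1R)-1-[(2R,4S,5S)-4-hydroxy-5-pentyloxolan-2-yl]dec-9-en-1-yl hexadecanoate | C=CCCCCCCC[C@@H](OC(=O)CCCCCCCCCCCCCCC)[C@H]1C[C@H](O)[C@H](CCCCC)O1 | target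

**Total step count:** 5. **Longest linear sequence:** 5 (1 → 3 → 4 → 6 → 11 → 13).

**Steps most likely to fail**

*Step 5.* The risks are:
- eroded syn selectivity next to the bulky C10 acyloxy group;
- an O10 → O9 acyl shift followed by a 5-exo closure of O10 onto C7;
- sluggish 5-endo closure.

The fallback sets out from 11. It replaces substrate control by catalyst control and splits the tandem reaction into two separate operations. First comes epoxidation with VO(OiPr)3, a C2-symmetric chiral bishydroxamic acid ligand and cumene hydroperoxide (toluene, 0 °C), a system suited to cis-homoallylic alcohols. This gives 12, now isolated on base-washed silica. Compound 12 is then closed on its own in a hydrogen-bond-donor medium (HFIP, rt) without added acid, so the ester has less chance to migrate. The fallback rejoins the route at 12 and goes on to 13.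

*Step 4.* The risks are participation or migration of the ester next to the activated oxirane, and the handling and stoichiometry of the acetylene-derived cuprate.

The fallback sets out from 6 and uses an sp-nucleophile followed by reduction. Lithium hept-1-ynide with BF3·OEt2 (THF, −78 °C, Yamaguchi–Hirao alkynylation) opens C8 to give (9R,10R)-9-hydroxynonadec-18-en-6-yn-10-yl hexadecanoate F1. Z-selective semihydrogenation follows (Lindlar Pd, quinoline, 1 atm H2, stopped at one equivalent). The alkyne outcompetes the terminal alkene for the catalyst surface. The fallback rejoins the route at 11.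

*Step 3.* The risk is that a weakly acidic fatty acid reacts poorly at a carbinol deactivated by the adjacent oxirane, giving low conversion and acyl-hydrazide by-products.

The fallback sets out from 4 and separates inversion from acylation:
- Mitsunobu reaction with 4-nitrobenzoic acid gives (1R)-1-[(2R)-oxiran-2-yl]dec-9-en-1-yl 4-nitrobenzoate F2.
- Brief methanolysis (K2CO3, MeOH, 0 °C, kept short to avoid Payne rearrangement) gives the threo alcohol (1R)-1-[(2R)-oxiran-2-yl]dec-9-en-1-ol F3.
- Palmitoyl chloride with pyridine and DMAP (retention) rejoins the route at 6.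

**Further compounds**
F0 | step 5 | none | none
F1 | step 4 | (9R,10R)-9-hydroxynonadec-18-en-6-yn-10-yl hexadecanoate | C=CCCCCCCC[C@@H](OC(=O)CCCCCCCCCCCCCCC)[C@H](O)CC#CCCCCC
F2 | step 3 | (1R)-1-[(2R)-oxiran-2-yl]dec-9-en-1-yl 4-nitrobenzoate | C=CCCCCCCC[C@@H](OC(=O)c1ccc(cc1)[N+](=O)[O-])[C@H]1CO1
F3 | step 3 | (1R)-1-[(2R)-oxiran-2-yl]dec-9-en-1-ol | C=CCCCCCCC[C@@H](O)[C@H]1CO1
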